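**Plan**
- Cuts: first the two benzyl ethers and a ring-D C=C. Then ring D (cyclohexane) is cut at two non-adjacent bonds: (i) from the ring A/D fusion CH that lies 1,4 to the alkyl-bearing carbon to its ring-D CH2 neighbour, and (ii) from the alkyl-bearing CH to the ring-D CH2 on the other fusion carbon.
- Enabling feature: in ring A one fusion carbon carries an exocyclic carbon (a ring-D CH2 in the target) and its ring-A neighbour carries only H. Written as a 1-formylcyclobutene, this C=C–CHO unit is a strained 1,3-dielectrophile (β-carbon and CHO). It matches the C-2/C-4 dinucleophile of a 3-oxododecanoate that brings in the whole C8–glycerol chain.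
- Forward order: rings A, B and C form together by reductive dimerisation of two molecules of cis-3,4-dichlorocyclobutene. Desymmetrising hydroboration, saturation of ring C, one-carbon homologation to CHO and desaturation give the enal. Ring D is closed by a [3+3] Michael/aldol annulation, the ketone is excised with alkene transposition, and hydrogenation/debenzylation ends the route.
- Stereochemistry: the four ring-B methines (cis,anti,cis) come from the dimerisation. The absolute sense comes from the ligand-controlled hydroboration of the C2h-symmetric diene. The two A/D fusion centres come from exo-face Michael attack and cis-only ring closure. The alkyl-bearing centre comes from hydrogenation on the convex face of ring D.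

Key step: step 8

Assumption: the (S)-configured bisphosphine of step 2 is taken to give the enantiomer of the mono-boronate drawn in the list; if the sense of induction is the opposite, the (R)-ligand is used and nothing else changes.

Ring letters: A = cyclobutane fused to the six-membered ring, B = middle cyclobutane, C = terminal cyclobutane, D = six-membered ring.

**Step 1**
Reactants: 1 cis-3,4-dichlorocyclobutene (2 equiv, two molecules combine)
Product: 2 anti-tricyclo[4.2.0.0^2,5]octa-3,7-diene
Conditions: Li(Hg) (lithium amalgam), Et2O, rt; the anti dimer is freed from any syn dimer by fractional distillation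
Reagents that add atoms: cis-3,4-dichlorocyclobutene (the second molecule of 1), Cl[C@H]1C=C[C@H]1Cl
Why: Reductive dechlorination and dimerisation of two C4H4 units (lithium amalgam is the known entry to the anti dimer, whereas sodium amalgam gives mainly the syn dimer) builds rings A, B and C at once and fixes the four ring-B methines in the cis,anti,cis arrangement of an achiral ladder.

**Step 2**
Reactants: 2 anti-tricyclo[4.2.0.0^2,5]octa-3,7-diene
Product: 3 exo-3-(pinacolboryl)-anti-tricyclo[4.2.0.0^2,5]oct-7-ene
Conditions: CuCl (5 mol%), (S)-DM-SEGPHOS (6 mol%), NaOt-Bu (10 mol%), B2pin2 (1 equiv), MeOH (2 equiv), THF, 0 °C → rt; 2 in threefold excess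
Reagents that add atoms: bis(pinacolato)diboron, CC1(C)OB(OC1(C)C)B1OC(C)(C)C(C)(C)O1
Why: Copper-catalysed enantioselective hydroboration of a meso-type cyclobutene (borylcupration on the exo face, then protonation by methanol); the ligand selects between the enantiotopic alkene carbons (the two related by the C2 axis give the same product), which fixes the absolute configuration of the ladder, and the excess of diene should hold back a second addition.

**Step 3**
Reactants: 3 exo-3-(pinacolboryl)-anti-tricyclo[4.2.0.0^2,5]oct-7-ene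
Product: 4 exo-3-(pinacolboryl)-anti-tricyclo[4.2.0.0^2,5]octane
Conditions: H2 (1 atm), Pd/C, EtOAc, rt
Reagents that add atoms: none
Why: Heterogeneous hydrogenation of the remaining strained cyclobutene should leave the C–B bond and the cyclobutanes untouched and creates no stereocentre.

**Step 4**
Reactants: 4 exo-3-(pinacolboryl)-anti-tricyclo[4.2.0.0^2,5]octane; 5 dichloromethane
Product: 7 anti-tricyclo[4.2.0.0^2,5]octane-3-carbaldehyde, via α-chloroboronate 6 (not isolated)
Conditions: n-BuLi, THF, −100 °C (LiCHCl2 from 5); then 4; ZnCl2, −100 °C → rt; then H2O2, aq NaHCO3, 0 °C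
Reagents that add atoms: hydrogen peroxide, OO
Why: Matteson homologation: the boronate complex of LiCHCl2 rearranges by 1,2-migration of the cyclobutyl carbon with retention, and oxidation of the α-chloroboronate collapses to the aldehyde, whose carbon is the future ring-D CH2 on the fusion carbon.

**Step 5**
Reactants: 7 anti-tricyclo[4.2.0.0^2,5]octane-3-carbaldehyde
Product: 9 anti-tricyclo[4.2.0.0^2,5]oct-3-ene-3-carbaldehyde, via α-selenoaldehyde 8 (not isolated)
Conditions: PhSeCl, EtOAc, rt; then NaIO4, THF–H2O, 0 °C → rt; used at once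
Reagents that add atoms: none
Why: α-Selenenylation of the enolisable aldehyde followed by selenoxide syn-elimination, which should go toward the ring CH2 because elimination toward the ring A/B fusion hydrogen would give a far more strained bicyclo[2.2.0]hex-1-ene-type alkene; the centre α to CHO is erased on purpose, and the handedness stays encoded in the ring-B centres and the position of CHO.

**Step 6**
Reactants: 10 1,3-bis(benzyloxy)propan-2-ol; 11 10-bromodecanoic acid
Product: 12 10-{[1,3-bis(benzyloxy)propan-2-yl]oxy}decanoic acid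
Conditions: NaH (2.2 equiv), DMF, 0 → 60 °C; aq HCl work-up
Reagents that add atoms: none
Why: Williamson ether synthesis of the secondary alkoxide on the primary bromide of the sodium carboxylate; no stereocentre is involved.

**Step 7**
Reactants: 12 10-{[1,3-bis(benzyloxy)propan-2-yl]oxy}decanoic acid; 13 mono-tert-butyl malonate
Product: 15 tert-butyl 12-{[1,3-bis(benzyloxy)propan-2-yl]oxy}-3-oxododecanoate, via acyl imidazolide 14 (not isolated)
Conditions: CDI, THF, rt; then 13, MgCl2, Et3N, MeCN, rt → 45 °C
Reagents that add atoms: none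
Why: Decarboxylative Claisen-type C-acylation of the magnesium malonate half ester by the acyl imidazolide gives the β-keto ester under nearly neutral conditions that spare the benzyl ethers.

**Step 8**
Reactants: 9 anti-tricyclo[4.2.0.0^2,5]oct-3-ene-3-carbaldehyde; 15 tert-butyl 12-{[1,3-bis(benzyloxy)propan-2-yl]oxy}-3-oxododecanoate
Product: 18 10-(8-{[1,3-bis(benzyloxy)propan-2-yl]oxy}octyl)tetracyclo[6.4.0.0^2,7.0^3,6]dodec-9-en-11-one, via Michael adduct 16 (not isolated), via ester enone 17 (not isolated)
Conditions: DBU (0.1 equiv), CH2Cl2, −20 → 0 °C; then TsOH·H2O (0.3 equiv), toluene, 80 °C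
Reagents that add atoms: none
Why: DBU forms the stabilised enolate of 15, whose C-2 adds to the β-carbon of the strain-activated cyclobutene enal 9 (Michael addition; first new bond, from the ring-A fusion CH to its ring-D CH2 neighbour); after acidification the γ-methylene enol of the ketone attacks the aldehyde carbon with loss of water (intramolecular aldol condensation; second new bond, from the exocyclic one-carbon arm to the chain-bearing carbon), and the tert-butyl ester then leaves as isobutene and CO2. The closest known reaction type is the Robinson-type Michael/aldol-condensation [3+3] cyclohexenone annulation of β-keto esters with α,β-unsaturated aldehydes, including its acid-promoted decarboxylative one-pot form with tert-butyl esters. Ring D closes in a 6-(enolendo)-exo-trig aldol. The fusion carbon that was the β-carbon is set by attack on the exo face of ring A, anti to ring B; the other fusion carbon, α to the aldehyde and later γ to the enone, is epimerisable and should be funnelled to the cis fusion because only the cis-1,2-disubstituted cyclobutane can close; the ester-bearing centre is transient. The step needs 1,4- over 1,2-addition and reaction at C-2 rather than C-4 of 15, which the soft doubly stabilised enolate, the strain release at the cyclobutene and the α-branched aldehyde should secure, and it needs the aldol to use the γ-methylene, which is secured because every other enol/carbonyl pairing would give a four-membered ring.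

**Step 9**
Reactants: 18 10-(8-{[1,3-bis(benzyloxy)propan-2-yl]oxy}octyl)tetracyclo[6.4.0.0^2,7.0^3,6]dodec-9-en-11-one
Product: 19 N-tosylhydrazone of 18
Conditions: TsNHNH2, MeOH, rt
Reagents that add atoms: p-toluenesulfonyl hydrazide, Cc1ccc(cc1)S(=O)(=O)NN
Why: Condensation of the enone carbonyl with the sulfonyl hydrazide; no stereocentre is touched, and the cis fusion is the stable one should the γ-centre equilibrate.

**Step 10**
Reactants: 19 N-tosylhydrazone of 18
Product: 21 10-(8-{[1,3-bis(benzyloxy)propan-2-yl]oxy}octyl)tetracyclo[6.4.0.0^2,7.0^3,6]dodec-10-ene, via allylic diazene 20 (not isolated)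
Conditions: catecholborane, CHCl3, 0 °C; then NaOAc·3H2O, 60 °C
Reagents that add atoms: none
Why: Reduction of the conjugated tosylhydrazone with 1,3-transposition: hydride adds to C=N, sulfinate is eliminated, and the allylic diazene loses N2 by a retro-ene shift that puts the new hydrogen on the former β-carbon (now CH2) and moves the alkene between the former carbonyl carbon and the alkyl-bearing carbon, so no epimerisable centre is left next to a carbonyl.

**Step 11**
Reactants: 21 10-(8-{[1,3-bis(benzyloxy)propan-2-yl]oxy}octyl)tetracyclo[6.4.0.0^2,7.0^3,6]dodec-10-ene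
Product: 22 2-{[8-(tetracyclo[6.4.0.0^2,7.0^3,6]dodecan-10-yl)octyl]oxy}propane-1,3-diol (target)
Conditions: H2 (1 atm), Pd/C, EtOAc–EtOH, rt
Reagents that add atoms: none
Why: Catalytic hydrogenation with hydrogenolysis of both benzyl ethers; syn-addition of H2 is expected on the convex face of the boat-like cis-fused ring D (the face of the two fusion hydrogens, away from ring A), which places the new hydrogen cis to them and the chain cis to ring A.

**Compound list**
1 | cis-3,4-dichlorocyclobutene | Cl[C@H]1C=C[C@H]1Cl | starting material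
2 | anti-tricyclo[4.2.0.0^2,5]octa-3,7-diene (cis,anti,cis) | C1=C[C@@H]2[C@H]3C=C[C@H]3[C@H]12 | intermediate
3 | exo-3-(4,4,5,5-tetramethyl-1,3,2-dioxaborolan-2-yl)-anti-tricyclo[4.2.0.0^2,5]oct-7-ene (boron anti to ring B) | CC1(C)OB(OC1(C)C)[C@H]1C[C@@H]2[C@H]3C=C[C@H]3[C@H]12 | intermediate
4 | exo-3-(4,4,5,5-tetramethyl-1,3,2-dioxaborolan-2-yl)-anti-tricyclo[4.2.0.0^2,5]octane | CC1(C)OB(OC1(C)C)[C@H]1C[C@@H]2[C@H]3CC[C@H]3[C@H]12 | intermediate
5 | dichloromethane | ClCCl | starting material
6 | 2-[chloro(anti-tricyclo[4.2.0.0^2,5]oct-3-yl)methyl]-4,4,5,5-tetramethyl-1,3,2-dioxaborolane | CC1(C)OB(OC1(C)C)C(Cl)[C@H]1C[C@@H]2[C@H]3CC[C@H]3[C@H]12 | intermediate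
7 | anti-tricyclo[4.2.0.0^2,5]octane-3-carbaldehyde (CHO exo) | O=C[C@H]1C[C@@H]2[C@H]3CC[C@H]3[C@H]12 | intermediate
8 | 3-(phenylselanyl)-anti-tricyclo[4.2.0.0^2,5]octane-3-carbaldehyde | O=CC1([Se]c2ccccc2)C[C@@H]2[C@H]3CC[C@H]3[C@H]12 | intermediate
9 | anti-tricyclo[4.2.0.0^2,5]oct-3-ene-3-carbaldehyde | O=CC1=C[C@@H]2[C@H]3CC[C@H]3[C@H]12 | intermediate
10 | 1,3-bis(benzyloxy)propan-2-ol | OC(COCc1ccccc1)COCc1ccccc1 | starting material
11 | 10-bromodecanoic acid | OC(=O)CCCCCCCCCBr | starting material
12 | 10-{[1,3-bis(benzyloxy)propan-2-yl]oxy}decanoic acid | OC(=O)CCCCCCCCCOC(COCc1ccccc1)COCc1ccccc1 | intermediate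
13 | mono-tert-butyl malonate | OC(=O)CC(=O)OC(C)(C)C | starting material
14 | 1-(10-{[1,3-bis(benzyloxy)propan-2-yl]oxy}decanoyl)imidazole | O=C(CCCCCCCCCOC(COCc1ccccc1)COCc1ccccc1)n1ccnc1 | intermediate
15 | tert-butyl 12-{[1,3-bis(benzyloxy)propan-2-yl]oxy}-3-oxododecanoate | CC(C)(C)OC(=O)CC(=O)CCCCCCCCCOC(COCc1ccccc1)COCc1ccccc1 | intermediate
16 | Michael adduct: tert-butyl 2-(3-formyl-anti-tricyclo[4.2.0.0^2,5]oct-4-yl)-3-oxo-12-alkoxydodecanoate (new C–C bond exo; centres α to CHO and α to the ester as mixtures) | O=CC1[C@@H](C(C(=O)OC(C)(C)C)C(=O)CCCCCCCCCOC(COCc2ccccc2)COCc2ccccc2)[C@@H]2[C@H]3CC[C@H]3[C@H]12 | intermediate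
17 | tert-butyl 10-(8-{[1,3-bis(benzyloxy)propan-2-yl]oxy}octyl)-11-oxotetracyclo[6.4.0.0^2,7.0^3,6]dodec-9-ene-12-carboxylate | c1ccccc1COCC(COCc1ccccc1)OCCCCCCCCC1=C[C@@H]2[C@H]3[C@@H]4CC[C@@H]4[C@H]3[C@@H]2C(C(=O)OC(C)(C)C)C1=O | intermediate
18 | 10-(8-{[1,3-bis(benzyloxy)propan-2-yl]oxy}octyl)tetracyclo[6.4.0.0^2,7.0^3,6]dodec-9-en-11-one (all fusions cis, neighbouring rings anti) | c1ccccc1COCC(COCc1ccccc1)OCCCCCCCCC1=C[C@@H]2[C@H]3[C@@H]4CC[C@@H]4[C@H]3[C@@H]2CC1=O | intermediate
19 | N-tosylhydrazone of 18 | c1ccccc1COCC(COCc1ccccc1)OCCCCCCCCC1=C[C@@H]2[C@H]3[C@@H]4CC[C@@H]4[C@H]3[C@@H]2CC1=NNS(=O)(=O)c1ccc(C)cc1 | intermediate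
20 | allylic diazene at C-11 of the dodec-9-ene | c1ccccc1COCC(COCc1ccccc1)OCCCCCCCCC1=C[C@@H]2[C@H]3[C@@H]4CC[C@@H]4[C@H]3[C@@H]2CC1N=N | intermediate
21 | 10-(8-{[1,3-bis(benzyloxy)propan-2-yl]oxy}octyl)tetracyclo[6.4.0.0^2,7.0^3,6]dodec-10-ene | c1ccccc1COCC(COCc1ccccc1)OCCCCCCCCC1=CC[C@@H]2[C@H](C1)[C@H]1[C@@H]3CC[C@@H]3[C@@H]21 | intermediate
22 | 2-{[8-(tetracyclo[6.4.0.0^2,7.0^3,6]dodecan-10-yl)octyl]oxy}propane-1,3-diol (all fusions cis, neighbouring rings anti, chain cis to ring A) | OCC(CO)OCCCCCCCC[C@H]1CC[C@@H]2[C@H](C1)[C@H]1[C@@H]3CC[C@@H]3[C@@H]21 | target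

**Totals**
Total step count: 11. Longest linear sequence: 9 (steps 1–5, then 8–11).

**Steps most likely to fail**

Step 8. What may go wrong: attack of the enolate at the aldehyde carbon instead of the β-carbon, base-induced oligomerisation of the strained enal, or diversion of the 1,5-keto aldehyde into a pyran instead of the carbocycle. The fallback keeps the same two ring-D bonds but makes them by an enamine α,α'-annulation under neutral conditions. It sets out from 12 (with 9) and comes back at 18. Acid 12 is converted with MeLi (2.2 equiv, THF, 0 °C) into the methyl ketone 11-{[1,3-bis(benzyloxy)propan-2-yl]oxy}undecan-2-one F1. Condensation with pyrrolidine (cat. TsOH, benzene, azeotropic removal of water) gives the less substituted enamine F2. F2 is combined with 9 in dioxane at rt to 60 °C: Stork-type Michael addition from the terminal carbon, then ring closure of the regenerated enamine onto the aldehyde. Buffered aqueous acetic acid then hydrolyses and dehydrates to 18 without any decarboxylation.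

Step 5. What may go wrong: slow syn-elimination into a four-membered ring, over-oxidation of the aldehyde, or loss of the volatile, polymerisation-prone enal on handling. The fallback builds the enal from a cyclobutenyl electrophile and brings the formyl carbon in as CO. It sets out from 4 and comes back at 9. Oxidation of 4 (NaBO3·4H2O, THF–H2O) gives the alcohol F3. DMP oxidation gives the ketone F4, whose handedness is already fixed by the ring-B centres. Enolisation toward the CH2, the only direction that avoids an alkene at the ring A/B fusion (LiN(SiMe3)2, PhNTf2, THF, −78 °C), gives the enol triflate F5. Reductive carbonylation (CO 1 atm, Et3SiH, Pd(OAc)2, dppp, Et3N, DMF, 60 °C) gives 9.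

Step 11. What may go wrong: poor facial selectivity at an alkene that is remote from the ring fusion, made worse by double-bond migration on palladium before addition. The fallback hydrogenates at the enone stage, where the alkene carbon is bonded directly to a fusion stereocentre, and removes the oxygen afterwards by a radical path. It sets out from 18 and comes back at 22. Hydrogenation of 18 (H2, Rh/Al2O3, EtOAc) is expected to add anti to ring A and keep the benzyl ethers, giving the saturated ketone F6. The ketone is reduced at once with NaBH4 (MeOH, −20 °C), so that the centre next to the carbonyl has little time to epimerise, giving the alcohol F7. NaH, CS2 and MeI give the xanthate F8. Barton–McCombie deoxygenation (Bu3SnH, AIBN, toluene, 80 °C) gives the dibenzyl ether F9. H2 over Pd/C then gives 22.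

**Further compounds**
F1 | step 8 | 11-{[1,3-bis(benzyloxy)propan-2-yl]oxy}undecan-2-one | CC(=O)CCCCCCCCCOC(COCc1ccccc1)COCc1ccccc1
F2 | step 8 | 1-(11-{[1,3-bis(benzyloxy)propan-2-yl]oxy}undec-1-en-2-yl)pyrrolidine | C=C(CCCCCCCCCOC(COCc1ccccc1)COCc1ccccc1)N1CCCC1
F3 | step 5 | exo-anti-tricyclo[4.2.0.0^2,5]octan-3-ol | O[C@H]1C[C@@H]2[C@H]3CC[C@H]3[C@H]12
F4 | step 5 | anti-tricyclo[4.2.0.0^2,5]octan-3-one | O=C1C[C@@H]2[C@H]3CC[C@H]3[C@H]12
F5 | step 5 | anti-tricyclo[4.2.0.0^2,5]oct-3-en-3-yl trifluoromethanesulfonate | O=S(=O)(OC1=C[C@@H]2[C@H]3CC[C@H]3[C@H]12)C(F)(F)F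
F6 | step 11 | 10-(8-{[1,3-bis(benzyloxy)propan-2-yl]oxy}octyl)tetracyclo[6.4.0.0^2,7.0^3,6]dodecan-11-one | c1ccccc1COCC(COCc1ccccc1)OCCCCCCCC[C@H]1C(=O)C[C@@H]2[C@H](C1)[C@H]1[C@@H]3CC[C@@H]3[C@@H]21
F7 | step 11 | 10-(8-{[1,3-bis(benzyloxy)propan-2-yl]oxy}octyl)tetracyclo[6.4.0.0^2,7.0^3,6]dodecan-11-ol | c1ccccc1COCC(COCc1ccccc1)OCCCCCCCC[C@H]1C(O)C[C@@H]2[C@H](C1)[C@H]1[C@@H]3CC[C@@H]3[C@@H]21
F8 | step 11 | O-[10-(8-{[1,3-bis(benzyloxy)propan-2-yl]oxy}octyl)tetracyclo[6.4.0.0^2,7.0^3,6]dodecan-11-yl] S-methyl dithiocarbonate | c1ccccc1COCC(COCc1ccccc1)OCCCCCCCC[C@H]1C(OC(=S)SC)C[C@@H]2[C@H](C1)[C@H]1[C@@H]3CC[C@@H]3[C@@H]21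
F9 | step 11 | 10-(8-{[1,3-bis(benzyloxy)propan-2-yl]oxy}octyl)tetracyclo[6.4.0.0^2,7.0^3,6]dodecane | c1ccccc1COCC(COCc1ccccc1)OCCCCCCCC[C@H]1CC[C@@H]2[C@H](C1)[C@H]1[C@@H]3CC[C@@H]3[C@@H]21
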